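## Retrosynthetic overview

- Numbering: ring A is C1–C6 (C1 bears the chain, C2 the acetate, C3 the ring angelate, C4 the methyl, C4–C5 the ring oxirane, C6 is CH2); the chain is C7 (=C14H2), C8 (angelate), C9, and the C10–C11 oxirane. The strategy rests on ring A having C1 and C2 as cis neighbours with the methyl on C4, para to C1. This is the endo adduct of (E)-1-acetoxy-3-methylbuta-1,3-diene and acrolein, formed through C1–C2 and C5–C6, with the formyl carbon becoming C7.
- Ring A is the only carbocycle and is closed first (step 2). Its C3=C4 alkene is then transposed to a C3 ketone with a C4=C5 alkene, reduced to the C3 alcohol cis to the acetate, and epoxidised under hydroxyl direction to give the C4–C5 oxirane.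
- Chain: the formyl group becomes a methyl ketone and then the C7 alkenyl triflate. The C7–C8 bond comes from a CrCl2/NiCl2 coupling with 4-methylpent-3-enal, and C8 is set by oxidation and CBS reduction.
- Both angelates come from angelic acid through one batch of a mixed anhydride made in step 10. The C10–C11 oxirane is made last by ketone-catalysed asymmetric epoxidation.

Key step: step 2

## Route

Step 1
Reactants: 1 3-methylbut-2-enal
Product: 2 (1E)-3-methylbuta-1,3-dien-1-yl acetate
Conditions: Ac2O, KOAc, Et3N, 120 °C; fractional distillation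
Reagents that add atoms: acetic anhydride, CC(=O)OC(C)=O
Why: Vinylogous enol acetylation, in which base removes a γ-proton while oxygen is acetylated, should give the conjugated dienyl acetate mainly as the E isomer, the only geometry that reaches the s-cis form needed in step 2.

Step 2
Reactants: 2 (1E)-3-methylbuta-1,3-dien-1-yl acetate; 3 acrolein
Product: 6 (1R,2S)-2-acetoxy-4-methylcyclohex-3-ene-1-carbaldehyde, via acrolein iminium chloride 4 (not isolated), via cycloadduct iminium chloride 5 (not isolated)
Conditions: (5S)-5-benzyl-2,2,3-trimethylimidazolidin-4-one hydrochloride (20 mol %), acrolein (3 equiv), MeNO2/H2O 95:5, 0 °C to rt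
Reagents that add atoms: none
Why: The amine hydrochloride and acrolein first form the E iminium ion 4, a much stronger dienophile than the free enal; diene 2 then adds across its C=C bond in one asynchronous pericyclic event, and water cleaves iminium 5 to release 6 and return the amine. The closest known reaction type is the iminium-catalysed enantioselective Diels–Alder reaction of 1-acyloxybutadienes with enals. Ring A is closed by an intermolecular [4+2] cycloaddition, suprafacial on both components, that forms C1–C2 and C5–C6. Both donors on the diene (O-acyl at one terminus, methyl at the 3-position) raise the HOMO coefficient at the unsubstituted CH2 terminus, so that carbon bonds to the β-carbon of 4 and C1 ends up next to C2 with the methyl on C4. C1 is set by the catalyst, whose benzyl arm covers one face of the iminium so that the diene adds to the open face (Si at C1); C2 is set relative to C1 by the endo transition state together with the E enol ester geometry, which places CHO and OAc cis. The step needs endo and enantiofacial selectivity, supplied by the fixed iminium geometry and the benzyl shield; the β-acetoxy aldehyde is carried on cold and without base so that it neither epimerises at C1 nor loses acetic acid.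

Step 3
Reactants: 6 (1R,2S)-2-acetoxy-4-methylcyclohex-3-ene-1-carbaldehyde
Product: 7 (1S,6S)-6-(1-hydroxyethyl)-3-methylcyclohex-2-en-1-yl acetate (both C7 epimers)
Conditions: MeMgBr (1.05 equiv), THF, −78 °C; sat. aq NH4Cl at −78 °C
Reagents that add atoms: methylmagnesium bromide, C[Mg]Br
Why: Grignard 1,2-addition to the aldehyde should be far faster than attack on the acetate at −78 °C, and the uncontrolled C7 carbinol centre is removed in step 4.

Step 4
Reactants: 7 (1S,6S)-6-(1-hydroxyethyl)-3-methylcyclohex-2-en-1-yl acetate
Product: 8 (1S,6R)-6-acetyl-3-methylcyclohex-2-en-1-yl acetate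
Conditions: Dess–Martin periodinane, NaHCO3, CH2Cl2, 0 °C to rt
Reagents that add atoms: none
Why: Buffered Dess–Martin oxidation should convert the secondary alcohol to the methyl ketone under non-basic conditions that leave the β-acetoxy ketone and the C1 centre intact.

Step 5
Reactants: 8 (1S,6R)-6-acetyl-3-methylcyclohex-2-en-1-yl acetate
Product: 10 1-[(1R,2S)-2-acetoxy-4-methylcyclohex-3-en-1-yl]ethenyl trifluoromethanesulfonate, via potassium enolate 9 (not isolated)
Conditions: KN(SiMe3)2 (1.05 equiv), THF, −78 °C (ketone added to base); then N-(5-chloropyridin-2-yl)-1,1,1-trifluoro-N-(trifluoromethylsulfonyl)methanesulfonamide (Comins' reagent), −78 °C; cold sat. aq NH4Cl work-up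
Reagents that add atoms: Comins' reagent, O=S(=O)(N(c1ccc(Cl)cn1)S(=O)(=O)C(F)(F)F)C(F)(F)F
Why: Kinetic deprotonation by the bulky amide should occur at the methyl group rather than at C1–H or the acetate, and O-sulfonylation of enolate 9 at −78 °C gives the terminal enol triflate before proton exchange could trigger loss of acetate (enol triflate formation).

Step 6
Reactants: 10 1-[(1R,2S)-2-acetoxy-4-methylcyclohex-3-en-1-yl]ethenyl trifluoromethanesulfonate
Product: 11 1-[(1R,2R,4R)-2-acetoxy-4-hydroxy-4-methyl-3-oxocyclohexyl]ethenyl trifluoromethanesulfonate (C4 hydroxyl trans to the C2 acetate)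
Conditions: RuCl3 (2 mol %), Oxone (2KHSO5·KHSO4·K2SO4), NaHCO3, EtOAc/MeCN/H2O, rt
Reagents that add atoms: potassium peroxymonosulfate (active part of Oxone), [K+].OOS(=O)(=O)[O-]
Why: RuO4-catalysed ketohydroxylation of a trisubstituted alkene should turn the CH carbon C3 into the ketone and leave the hydroxyl on tertiary C4, with attack anti to the allylic acetate; the electron-poor enol triflate alkene should be spared and the C4 configuration is erased in step 7.

Step 7
Reactants: 11 1-[(1R,2R,4R)-2-acetoxy-4-hydroxy-4-methyl-3-oxocyclohexyl]ethenyl trifluoromethanesulfonate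
Product: 13 1-[(1R,2R)-2-acetoxy-4-methyl-3-oxocyclohex-4-en-1-yl]ethenyl trifluoromethanesulfonate, via chlorosulfite 12 (not isolated)
Conditions: SOCl2, pyridine, CH2Cl2, −20 to 0 °C
Reagents that add atoms: none
Why: Anti E2 elimination of the tertiary chlorosulfite with the axial C5 hydrogen should give the more stable endocyclic conjugated enone, since C3 carries no hydrogen and elimination into the methyl group would give the less stable exocyclic enone (dehydration of a tertiary α-ketol).

Step 8
Reactants: 13 1-[(1R,2R)-2-acetoxy-4-methyl-3-oxocyclohex-4-en-1-yl]ethenyl trifluoromethanesulfonate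
Product: 14 1-[(1R,2R,3S)-2-acetoxy-3-hydroxy-4-methylcyclohex-4-en-1-yl]ethenyl trifluoromethanesulfonate
Conditions: NaBH4, CeCl3·7H2O, MeOH, −78 °C; AcOH quench
Reagents that add atoms: none
Why: Luche 1,2-reduction should deliver hydride axially to C3 from the face opposite the pseudoaxial C2 acetate and the C1 substituent, placing the new hydroxyl cis to the acetate.

Step 9
Reactants: 14 1-[(1R,2R,3S)-2-acetoxy-3-hydroxy-4-methylcyclohex-4-en-1-yl]ethenyl trifluoromethanesulfonate
Product: 15 epoxy alcohol: 14 with a C4–C5 oxirane whose oxygen is cis to the C3 hydroxyl (C7, OAc, OH and oxirane O all on one face of ring A)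
Conditions: VO(acac)2 (5 mol %), t-BuOOH, CH2Cl2, 0 °C to rt
Reagents that add atoms: tert-butyl hydroperoxide, CC(C)(C)OO
Why: Hydroxyl-directed epoxidation should deliver oxygen to the C4=C5 alkene on the face of the C3 hydroxyl, while the electron-poor enol triflate alkene has no directing group and stays intact.

Step 10
Reactants: 16 angelic acid [(Z)-2-methylbut-2-enoic acid]
Product: 17 angelic 2,4,6-trichlorobenzoic anhydride (toluene stock solution)
Conditions: 2,4,6-trichlorobenzoyl chloride (1.0 equiv), Et3N (1.1 equiv), toluene, 0 °C to rt; filtered under argon from Et3N·HCl; filtrate kept at −20 °C and drawn on for steps 11 and 16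
Reagents that add atoms: 2,4,6-trichlorobenzoyl chloride, O=C(Cl)c1c(Cl)cc(Cl)cc1Cl
Why: Acyl substitution of the acid chloride by triethylammonium angelate (Yamaguchi mixed anhydride formation) should give the anhydride without a nucleophilic catalyst, so the Z geometry of the acid is kept; one batch is made on a scale that serves both angeloylations.

Step 11
Reactants: 15 epoxy alcohol; 17 angelic 2,4,6-trichlorobenzoic anhydride
Product: 18 C3 angelate of 15
Conditions: 17 (3 equiv, toluene solution), Et3N, toluene, 75 °C
Reagents that add atoms: none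
Why: In this Yamaguchi-type esterification the hindered C3 hydroxyl should attack the angeloyl carbonyl of 17, the aryl carbonyl being screened by its two ortho chlorines; the C3–O bond is untouched, so C3 is retained, and the absence of a nucleophilic pyridine catalyst limits Z to E isomerisation of the acyl group.

Step 12
Reactants: 19 4-methylpent-3-en-1-ol
Product: 20 4-methylpent-3-enal
Conditions: Dess–Martin periodinane, NaHCO3, CH2Cl2, 0 °C; filtered solution used at once
Reagents that add atoms: none
Why: Buffered Dess–Martin oxidation should give the β,γ-unsaturated aldehyde without moving the double bond into conjugation.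

Step 13
Reactants: 18 C3 angelate alkenyl triflate; 20 4-methylpent-3-enal
Product: 22 allylic alcohol: 18 with the C7 triflate replaced by CH(OH)CH2CH=C(CH3)2 (both C8 epimers), via alkenylchromium dichloride 21 (not isolated)
Conditions: CrCl2 (6 equiv), NiCl2 (2 mol %), 20 (3 equiv), DMF, rt
Reagents that add atoms: none
Why: In this Nozaki–Hiyama–Kishi coupling zerovalent nickel inserts into the C7–OTf bond and passes the alkenyl group to chromium, and the trivalent alkenylchromium 21 adds only to the aldehyde, tolerating both esters and the oxirane; C8 is not controlled here and is reset in steps 14 and 15.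

Step 14
Reactants: 22 allylic alcohol (C8 epimers)
Product: 23 enone: 22 with C8 as a ketone (C7(=CH2)–C(=O)–CH2–CH=C(CH3)2)
Conditions: Dess–Martin periodinane, NaHCO3, CH2Cl2, 0 °C; rapid filtration through neutral silica
Reagents that add atoms: none
Why: Buffered Dess–Martin oxidation of the allylic alcohol should converge both C8 epimers on one ketone under conditions mild enough to keep the C10=C11 alkene out of conjugation.

Step 15
Reactants: 23 enone
Product: 24 (8S)-allylic alcohol
Conditions: (R)-1-methyl-3,3-diphenyltetrahydro-1H,3H-pyrrolo[1,2-c][1,3,2]oxazaborole [(R)-Me-CBS, 1 equiv], catecholborane, toluene, −78 °C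
Reagents that add atoms: none
Why: In this Corey–Bakshi–Shibata reduction the α-branched alkenyl group acts as the large substituent and the C9 methylene as the small one, so the (R)-oxazaborolidine should deliver hydride to the face that gives the 8S alcohol, as it gives (S)-1-phenylethanol from acetophenone; catecholborane at low temperature avoids hydroboration.

Step 16
Reactants: 24 (8S)-allylic alcohol; 17 angelic 2,4,6-trichlorobenzoic anhydride
Product: 25 bis-angelate: 24 with the C8 hydroxyl esterified as the (Z)-2-methylbut-2-enoate
Conditions: 17 (3 equiv, second portion of the toluene solution from step 10), Et3N, toluene, 75 °C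
Reagents that add atoms: none
Why: The same Yamaguchi-type acylation should esterify the less hindered C8 hydroxyl with retention at C8, which also removes the free hydroxyl before the chain oxirane is made.

Step 17
Reactants: 25 bis-angelate
Product: 26 CNP0118696.1
Conditions: 1,2:4,5-di-O-isopropylidene-β-L-erythro-2,3-hexodiulo-2,6-pyranose (L-fructose-derived Shi ketone, 30 mol %), Oxone (2KHSO5·KHSO4·K2SO4), K2CO3, Bu4NHSO4, MeCN/dimethoxymethane/aq Na2B4O7 buffer, 0 °C
Reagents that add atoms: potassium peroxymonosulfate (active part of Oxone), [K+].OOS(=O)(=O)[O-]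
Why: Shi epoxidation should oxidise only the electron-rich trisubstituted C10=C11 alkene, the 1,1-disubstituted and angelate alkenes being too electron-poor or hindered, and the L-fructose-derived ketone should give the 10S oxirane through the spiro transition state, since the D-fructose ketone gives R with R–CH=C(CH3)2 alkenes.

## Compound list

1 | 3-methylbut-2-enal | CC(C)=CC=O | starting material
2 | (1E)-3-methylbuta-1,3-dien-1-yl acetate | C=C(C)/C=C/OC(C)=O | intermediate
3 | acrolein | C=CC=O | starting material
4 | acrolein iminium chloride of the (5S)-imidazolidinone (E) | C=C/C=[N+]1\[C@@H](Cc2ccccc2)C(=O)N(C)C1(C)C.[Cl-] | intermediate (not isolated)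
5 | cycloadduct iminium chloride | [Cl-].CC1(C)N(C)C(=O)[C@H](Cc2ccccc2)[N+]1=C[C@@H]1CCC(C)=C[C@@H]1OC(C)=O | intermediate (not isolated)
6 | (1R,2S)-2-acetoxy-4-methylcyclohex-3-ene-1-carbaldehyde | O=C[C@@H]1CCC(C)=C[C@@H]1OC(C)=O | intermediate
7 | (1S,6S)-6-(1-hydroxyethyl)-3-methylcyclohex-2-en-1-yl acetate, C7 epimers | CC(O)[C@@H]1CCC(C)=C[C@@H]1OC(C)=O | intermediate
8 | (1S,6R)-6-acetyl-3-methylcyclohex-2-en-1-yl acetate | CC(=O)[C@@H]1CCC(C)=C[C@@H]1OC(C)=O | intermediate
9 | potassium enolate of 8 (C7–O, C7=C14) | C=C([O-])[C@@H]1CCC(C)=C[C@@H]1OC(C)=O.[K+] | intermediate (not isolated)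
10 | 1-[(1R,2S)-2-acetoxy-4-methylcyclohex-3-en-1-yl]ethenyl trifluoromethanesulfonate | C=C(OS(=O)(=O)C(F)(F)F)[C@@H]1CCC(C)=C[C@@H]1OC(C)=O | intermediate
11 | 1-[(1R,2R,4R)-2-acetoxy-4-hydroxy-4-methyl-3-oxocyclohexyl]ethenyl trifluoromethanesulfonate | C=C(OS(=O)(=O)C(F)(F)F)[C@@H]1CC[C@@](C)(O)C(=O)[C@@H]1OC(C)=O | intermediate
12 | chlorosulfite of 11 at the C4 oxygen | C=C(OS(=O)(=O)C(F)(F)F)[C@@H]1CC[C@@](C)(OS(=O)Cl)C(=O)[C@@H]1OC(C)=O | intermediate (not isolated)
13 | 1-[(1R,2R)-2-acetoxy-4-methyl-3-oxocyclohex-4-en-1-yl]ethenyl trifluoromethanesulfonate | C=C(OS(=O)(=O)C(F)(F)F)[C@@H]1CC=C(C)C(=O)[C@@H]1OC(C)=O | intermediate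
14 | 1-[(1R,2R,3S)-2-acetoxy-3-hydroxy-4-methylcyclohex-4-en-1-yl]ethenyl trifluoromethanesulfonate | C=C(OS(=O)(=O)C(F)(F)F)[C@@H]1CC=C(C)[C@H](O)[C@@H]1OC(C)=O | intermediate
15 | epoxy alcohol: C4–C5 oxirane cis to the C3 hydroxyl, C2 acetate, C7 alkenyl triflate | C=C(OS(=O)(=O)C(F)(F)F)[C@@H]1C[C@@H]2O[C@]2(C)[C@H](O)[C@@H]1OC(C)=O | intermediate
16 | angelic acid, (Z)-2-methylbut-2-enoic acid | C/C=C(/C)C(=O)O | starting material
17 | angelic 2,4,6-trichlorobenzoic anhydride | C/C=C(/C)C(=O)OC(=O)c1c(Cl)cc(Cl)cc1Cl | intermediate
18 | C3 angelate of 15 | C=C(OS(=O)(=O)C(F)(F)F)[C@@H]1C[C@@H]2O[C@]2(C)[C@H](OC(=O)/C(C)=C\C)[C@@H]1OC(C)=O | intermediate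
19 | 4-methylpent-3-en-1-ol | CC(C)=CCCO | starting material
20 | 4-methylpent-3-enal | CC(C)=CCC=O | intermediate
21 | alkenylchromium dichloride from 18 (trivalent chromium on C7) | C=C([Cr](Cl)Cl)[C@@H]1C[C@@H]2O[C@]2(C)[C@H](OC(=O)/C(C)=C\C)[C@@H]1OC(C)=O | intermediate (not isolated)
22 | C8 allylic alcohol, both C8 epimers | C=C(C(O)CC=C(C)C)[C@@H]1C[C@@H]2O[C@]2(C)[C@H](OC(=O)/C(C)=C\C)[C@@H]1OC(C)=O | intermediate
23 | C8 ketone (exo-methylene enone) | C=C(C(=O)CC=C(C)C)[C@@H]1C[C@@H]2O[C@]2(C)[C@H](OC(=O)/C(C)=C\C)[C@@H]1OC(C)=O | intermediate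
24 | (8S)-allylic alcohol | C=C([C@H](CC=C(C)C)O)[C@@H]1C[C@@H]2O[C@]2(C)[C@H](OC(=O)/C(C)=C\C)[C@@H]1OC(C)=O | intermediate
25 | 3,8-bis-angelate with C10=C11 alkene | C=C([C@H](CC=C(C)C)OC(=O)/C(C)=C\C)[C@@H]1C[C@@H]2O[C@]2(C)[C@H](OC(=O)/C(C)=C\C)[C@@H]1OC(C)=O | intermediate
26 | CNP0118696.1, (1S,2R,3R,4S,5S,8S,10S) in the numbering used here | C=C([C@H](C[C@@H]1OC1(C)C)OC(=O)/C(C)=C\C)[C@@H]1C[C@@H]2O[C@]2(C)[C@H](OC(=O)/C(C)=C\C)[C@@H]1OC(C)=O | target

## Step count and risks

Total: 17 steps. Longest linear sequence: 15 steps (steps 1–9, 11 and 13–17); steps 10 and 12 are one-step side branches.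

**Step 7.** The elimination may run into the C4 methyl group to give the exocyclic enone, or stall at a tertiary chloride. The fallback avoids the ketol and sets out from alkenyl triflate 10. Nitrosyl chloride (isopentyl nitrite, HCl, CH2Cl2, −10 °C) should add NO to C3 and chloride to tertiary C4 and tautomerise to the α-chloro oxime F1. Warming in pyridine/DMF removes HCl toward C5 and should give the conjugated oxime F2; this nitrosochlorination–dehydrochlorination of 1-methylcyclohexenes is known to place the new alkene in the ring. Oxime exchange with aqueous glyoxylic acid then releases the ketone, and the route is rejoined at enone 13.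

**Step 11.** Slow acylation of the crowded C3 hydroxyl may let Z to E isomerisation of the angeloyl unit and acetyl migration from the C2 to the C3 oxygen compete. The fallback sets out from epoxy alcohol 15. It is esterified at room temperature with 2-[bis(2,2,2-trifluoroethoxy)phosphoryl]propanoic acid (DCC, catalytic 4-(dimethylamino)pyridine, CH2Cl2) to the phosphonopropionate ester F3, an acyl group that cannot isomerise. A Still–Gennari olefination of F3 with acetaldehyde (KN(SiMe3)2, 18-crown-6, THF, −78 °C) then builds the Z-2-methylbut-2-enoate in place, and the route is rejoined at angelate 18.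

**Step 14.** At the ketone stage the C10=C11 double bond may shift into conjugation with the new C8 carbonyl, and the exo-methylene enone may be lost by conjugate addition. The fallback never passes through a C8 ketone and sets out from alkenyl triflate 18. Reductive carbonylation (Pd(PPh3)4, CO, Bu3SnH, THF, 50 °C) should give the enal F4. Brown allylation with (−)-B-allyldiisopinocampheylborane (from (+)-α-pinene; Et2O, −78 °C, ethanolamine work-up) should set C8 by reagent control and give the (8S)-homoallylic alcohol F5. Cross-metathesis of F5 with 2-methylbut-2-ene, using the second-generation Grubbs catalyst (H2IMes)(PCy3)Cl2Ru=CHPh, converts the allyl terminus into the prenyl terminus, and the route is rejoined at (8S)-alcohol 24.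

Further compounds
F1 | step 7 | α-chloro oxime: 10 with C3 as C=NOH and C4 bearing Cl and CH3 | C=C(OS(=O)(=O)C(F)(F)F)[C@@H]1CCC(C)(Cl)C(=NO)[C@@H]1OC(C)=O
F2 | step 7 | conjugated oxime: oxime of enone 13 | C=C(OS(=O)(=O)C(F)(F)F)[C@@H]1CC=C(C)C(=NO)[C@@H]1OC(C)=O
F3 | step 11 | C3 2-[bis(2,2,2-trifluoroethoxy)phosphoryl]propanoate of 15 | C=C(OS(=O)(=O)C(F)(F)F)[C@@H]1C[C@@H]2O[C@]2(C)[C@H](OC(=O)C(C)P(=O)(OCC(F)(F)F)OCC(F)(F)F)[C@@H]1OC(C)=O
F4 | step 14 | enal: 18 with the C7 triflate replaced by CHO | C=C(C=O)[C@@H]1C[C@@H]2O[C@]2(C)[C@H](OC(=O)/C(C)=C\C)[C@@H]1OC(C)=O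
F5 | step 14 | (8S)-homoallylic alcohol with an allyl group on C8 | C=C([C@H](CC=C)O)[C@@H]1C[C@@H]2O[C@]2(C)[C@H](OC(=O)/C(C)=C\C)[C@@H]1OC(C)=O
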